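**Plan**

1. Locants: dioxane ring O1–O2–C3–C4–C5–C6, propanoate stereocentre Cα, side chain C1'–C6' counted from C6. The enabling feature is the unsubstituted C4–C5 bridge between the two peroxy-bearing carbons C3 and C6: it can be made as a C4=C5 alkene and then saturated.
2. Retrosynthesis: (i) C4–C5, as the C4=C5 bond of a 3,6-dihydro-1,2-dioxine, by ring-closing metathesis of an open-chain bis-allylic peroxide; (ii) O2–C3 by invertive displacement of an α-triflyloxy ester by a tertiary hydroperoxide; (iii) O1–C6 by invertive perhydrolysis of an epoxy alcohol with H2O2; (iv) C2'–C3' by B-alkyl Suzuki coupling.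
3. Forward: dihydro-β-ionone → (E)-vinyl iodide → ring enone → C20 allylic alcohol → epoxide → tertiary hydroperoxide; union with an aldol-derived triflate gives the acyclic peroxide; the dioxine ring, the only ring formed, is closed in the penultimate step and reduced with diimide.
4. Stereochemistry: C6 from Sharpless epoxidation followed by inversion; Cα and C3 from one Evans syn-aldol, C3 then inverted in the peroxide-forming SN2 step (anti array); the E-alkenes from syn-carboalumination and from the commercial (E)-enynol.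
5. Helpers: the ester carbonyl that activates C3 for SN2 is afterwards turned into the C4 vinyl carbon; the diol carbon left by the epoxidation handle leaves as formaldehyde; the C4=C5 unsaturation is removed by diimide.

Key step: step 16

**Route**

Step 1
Reactants: 1 dihydro-β-ionone [4-(2,6,6-trimethylcyclohex-1-en-1-yl)butan-2-one]
Product: 3 2-(but-3-yn-1-yl)-1,3,3-trimethylcyclohex-1-ene, via enol phosphate 2 (not isolated)
Conditions: LiN(iPr)2 (1.05 equiv), THF, −78 °C; ClP(O)(OEt)2, −78 °C to rt; LiN(iPr)2 (2.3 equiv), −78 °C to rt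
Reagents that add atoms: none
Why: Negishi alkyne synthesis from a methyl ketone: kinetic enolisation on the methyl side, O-phosphorylation and twofold elimination of the enol phosphate give the terminal alkyne; no stereocenter is involved.

Step 2
Reactants: 3 2-(but-3-yn-1-yl)-1,3,3-trimethylcyclohex-1-ene
Product: 5 2-[(3E)-4-iodo-3-methylbut-3-en-1-yl]-1,3,3-trimethylcyclohex-1-ene, via alkenylalane 4 (not isolated)
Conditions: AlMe3 (2 equiv), Cp2ZrCl2 (0.25 equiv), (CH2Cl)2, rt; then I2, THF, −30 to 0 °C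
Reagents that add atoms: trimethylaluminium C[Al](C)C; iodine II
Why: Zirconium-catalysed syn-carboalumination (Negishi) places Me on the internal and Al on the terminal alkyne carbon, and iodinolysis with retention gives the (E)-trisubstituted vinyl iodide.

Step 3
Reactants: 5 2-[(3E)-4-iodo-3-methylbut-3-en-1-yl]-1,3,3-trimethylcyclohex-1-ene
Product: 6 3-[(3E)-4-iodo-3-methylbut-3-en-1-yl]-2,4,4-trimethylcyclohex-2-en-1-one
Conditions: CrO3 (12 equiv), 3,5-dimethylpyrazole (12 equiv), CH2Cl2, −20 °C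
Reagents that add atoms: chromium trioxide O=[Cr](=O)=O
Why: Allylic oxidation with the CrO3–3,5-dimethylpyrazole complex should go at the ring CH2 next to the electron-rich tetrasubstituted alkene, which gives the endocyclic conjugated enone, rather than at the more hindered side-chain CH2 or next to the electron-poor iodoalkene; no stereocenter is involved.

Step 4
Reactants: 7 (2E)-3-methylpent-2-en-4-yn-1-ol
Product: 8 (2E)-3-methylpenta-2,4-dien-1-ol
Conditions: H2 (1 atm, stopped at 1 equiv), Pd/CaCO3 poisoned with Pb(OAc)2, quinoline, EtOAc, rt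
Reagents that add atoms: none
Why: Semihydrogenation of the terminal alkyne of the conjugated enyne over lead-poisoned palladium (Lindlar reduction) stops at the diene and keeps the E-trisubstituted alkene.

Step 5
Reactants: 8 (2E)-3-methylpenta-2,4-dien-1-ol; 6 3-[(3E)-4-iodo-3-methylbut-3-en-1-yl]-2,4,4-trimethylcyclohex-2-en-1-one
Product: 10 3-[(3E,7E)-9-hydroxy-3,7-dimethylnona-3,7-dien-1-yl]-2,4,4-trimethylcyclohex-2-en-1-one, via alkylborane 9 (not isolated)
Conditions: 8, 9-BBN-H (2.2 equiv), THF, 0 °C to rt; then aq. Cs2CO3 (3 equiv), 6, PdCl2(dppf) (5 mol%), AsPh3 (5 mol%), DMF, rt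
Reagents that add atoms: none
Why: 9-BBN hydroborates only the terminal vinyl group of the diene (boron at the terminal carbon, the hydroxyl masked as its borinate), and the primary alkylborane couples with the vinyl iodide with retention of alkene geometry (B-alkyl Suzuki–Miyaura coupling), residual B–H being destroyed by the aqueous base before enone 6 is added.

Step 6
Reactants: 10 3-[(3E,7E)-9-hydroxy-3,7-dimethylnona-3,7-dien-1-yl]-2,4,4-trimethylcyclohex-2-en-1-one
Product: 11 3-{(3E)-6-[(2S,3S)-3-(hydroxymethyl)-2-methyloxiran-2-yl]-3-methylhex-3-en-1-yl}-2,4,4-trimethylcyclohex-2-en-1-one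
Conditions: Ti(OiPr)4 (10 mol%), L-(+)-diethyl tartrate (12 mol%), t-BuOOH (2 equiv), 4 Å molecular sieves, CH2Cl2, −20 °C
Reagents that add atoms: tert-butyl hydroperoxide CC(C)(C)OO
Why: Sharpless asymmetric epoxidation: the titanium tartrate complex delivers oxygen to one face of the E-allylic alcohol only (catalyst control, (2S,3S) with L-(+)-tartrate) and ignores the remote trisubstituted alkene and the enone.

Step 7
Reactants: 11 3-{(3E)-6-[(2S,3S)-3-(hydroxymethyl)-2-methyloxiran-2-yl]-3-methylhex-3-en-1-yl}-2,4,4-trimethylcyclohex-2-en-1-one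
Product: 12 3-[(3E,7R,8S)-7-hydroperoxy-8,9-dihydroxy-3,7-dimethylnon-3-en-1-yl]-2,4,4-trimethylcyclohex-2-en-1-one
Conditions: anhydrous H2O2 in Et2O (10 equiv), H3PMo12O40 (3 mol%), 0 °C to rt
Reagents that add atoms: hydrogen peroxide OO
Why: Acid-catalysed perhydrolysis of the trisubstituted epoxide: H2O2 attacks the tertiary carbon with inversion (borderline SN2 epoxide opening), which sets the quaternary peroxy centre (future C6) and leaves a 1,2-diol, while the hindered conjugated ketone should be slow to form a peroxyketal.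

Step 8
Reactants: 13 (4S)-4-benzyl-3-propanoyl-1,3-oxazolidin-2-one; 14 methyl glyoxylate (freshly distilled)
Product: 17 methyl (2S,3S)-4-[(4S)-4-benzyl-2-oxo-1,3-oxazolidin-3-yl]-2-hydroxy-3-methyl-4-oxobutanoate, via boron enolate 15 (not isolated), via boron aldolate 16 (not isolated)
Conditions: Bu2BOTf (1.1 equiv), Et3N (1.3 equiv), CH2Cl2, 0 °C; 14, −78 to 0 °C; then pH 7 buffer, MeOH, H2O2, 0 °C
Reagents that add atoms: none
Why: Evans syn-aldol reaction: the (Z)-boron enolate adds to the glyoxylate through a chair transition state on the face away from the benzyl group, setting Cα (S) and the carbinol centre (S, syn) in one step.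

Step 9
Reactants: 17 methyl (2S,3S)-4-[(4S)-4-benzyl-2-oxo-1,3-oxazolidin-3-yl]-2-hydroxy-3-methyl-4-oxobutanoate
Product: 18 dimethyl (2S,3S)-2-hydroxy-3-methylbutanedioate
Conditions: MeMgBr (1.5 equiv) added to MeOH/CH2Cl2 (gives MeOMgBr), then 17, 0 °C
Reagents that add atoms: methoxymagnesium bromide CO[Mg]Br (from MeMgBr and methanol)
Why: Methanolysis of the exocyclic imide carbonyl with MeOMgBr (auxiliary removal by transesterification) frees the methyl ester without retro-aldol cleavage or epimerisation.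

Step 10
Reactants: 18 dimethyl (2S,3S)-2-hydroxy-3-methylbutanedioate
Product: 19 dimethyl (2S,3S)-3-methyl-2-[(trifluoromethanesulfonyl)oxy]butanedioate
Conditions: Tf2O (1.15 equiv), 2,6-lutidine (1.3 equiv), CH2Cl2, −78 °C; cold filtration through silica, used at once
Reagents that add atoms: trifluoromethanesulfonic anhydride O=S(=O)(OS(=O)(=O)C(F)(F)F)C(F)(F)F
Why: O-Sulfonylation of the α-hydroxy ester with retention gives an α-triflyloxy ester, an electrophile activated for SN2 by the adjacent carbonyl.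

Step 11
Reactants: 12 3-[(3E,7R,8S)-7-hydroperoxy-8,9-dihydroxy-3,7-dimethylnon-3-en-1-yl]-2,4,4-trimethylcyclohex-2-en-1-one; 19 dimethyl (2S,3S)-3-methyl-2-[(trifluoromethanesulfonyl)oxy]butanedioate
Product: 20 dimethyl (2R,3S)-2-{[(2S,3R,6E)-1,2-dihydroxy-3,7-dimethyl-9-(2,6,6-trimethyl-3-oxocyclohex-1-en-1-yl)non-6-en-3-yl]peroxy}-3-methylbutanedioate
Conditions: 12, KOt-Bu (1.0 equiv), THF, −78 °C; then 19 (1.2 equiv), −78 to −30 °C
Reagents that add atoms: none
Why: Williamson-type peroxide synthesis: the potassium salt of the tertiary hydroperoxide displaces the α-carbonyl triflate by SN2 with inversion, which turns the syn aldol array into the required anti (αS,3S) array, and one equivalent of base with the weakly basic peroxide anion limits E2 elimination and Kornblum–DeLaMare cleavage of the α-peroxy ester.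

Step 12
Reactants: 20 dimethyl (2R,3S)-2-{[(2S,3R,6E)-1,2-dihydroxy-3,7-dimethyl-9-(2,6,6-trimethyl-3-oxocyclohex-1-en-1-yl)non-6-en-3-yl]peroxy}-3-methylbutanedioate
Product: 21 methyl (2S,3R)-3-{[(2S,3R,6E)-1,2-dihydroxy-9-(3-hydroxy-2,6,6-trimethylcyclohex-1-en-1-yl)-3,7-dimethylnon-6-en-3-yl]peroxy}-2-methyl-4-oxobutanoate (mixture of epimers at the ring carbinol carbon)
Conditions: iBu2AlH (4.5 equiv), CH2Cl2, −78 °C; Rochelle salt work-up
Reagents that add atoms: none
Why: Partial reduction with iBu2AlH at −78 °C: the α-peroxy ester, the more electrophilic of the two esters, is held as a chelated aluminium hemiacetal that gives the aldehyde on work-up, the α-branched ester and the O–O bond should survive, and the enone carbonyl is reduced 1,2 to an allylic alcohol that step 15 oxidises back; C3 is not touched.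

Step 13
Reactants: 21 methyl (2S,3R)-3-{[(2S,3R,6E)-1,2-dihydroxy-9-(3-hydroxy-2,6,6-trimethylcyclohex-1-en-1-yl)-3,7-dimethylnon-6-en-3-yl]peroxy}-2-methyl-4-oxobutanoate
Product: 22 methyl (2S,3R)-3-{[(2R,5E)-8-(3-hydroxy-2,6,6-trimethylcyclohex-1-en-1-yl)-2,6-dimethyl-1-oxooct-5-en-2-yl]peroxy}-2-methyl-4-oxobutanoate (mixture of epimers at the ring carbinol carbon)
Conditions: NaIO4 (1.5 equiv), THF/pH 7 phosphate buffer, 0 °C
Reagents that add atoms: none
Why: Periodate glycol cleavage removes the carbon that served as the epoxidation handle and leaves a non-enolisable tertiary α-peroxy aldehyde; no stereocenter is touched.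

Step 14
Reactants: 22 methyl (2S,3R)-3-{[(2R,5E)-8-(3-hydroxy-2,6,6-trimethylcyclohex-1-en-1-yl)-2,6-dimethyl-1-oxooct-5-en-2-yl]peroxy}-2-methyl-4-oxobutanoate
Product: 23 methyl (2S,3S)-3-{[(3R,6E)-9-(3-hydroxy-2,6,6-trimethylcyclohex-1-en-1-yl)-3,7-dimethylnona-1,6-dien-3-yl]peroxy}-2-methylpent-4-enoate (mixture of epimers at the ring carbinol carbon)
Conditions: Ph3PCH3Br (4 equiv), KN(SiMe3)2 (3.8 equiv), THF, 0 °C; the ylide solution added to 22 at −78 °C, then to −20 °C
Reagents that add atoms: methyltriphenylphosphonium bromide C[P+](c1ccccc1)(c1ccccc1)c1ccccc1.[Br-]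
Why: Twofold Wittig methylenation; at −78 °C addition of the ylide to the two aldehydes should outrun enolisation of the α-peroxy aldehyde, which would epimerise C3 or start a Kornblum–DeLaMare cleavage.

Step 15
Reactants: 23 methyl (2S,3S)-3-{[(3R,6E)-9-(3-hydroxy-2,6,6-trimethylcyclohex-1-en-1-yl)-3,7-dimethylnona-1,6-dien-3-yl]peroxy}-2-methylpent-4-enoate
Product: 24 methyl (2S,3S)-3-{[(3R,6E)-3,7-dimethyl-9-(2,6,6-trimethyl-3-oxocyclohex-1-en-1-yl)nona-1,6-dien-3-yl]peroxy}-2-methylpent-4-enoate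
Conditions: MnO2 (activated, 20 equiv), CH2Cl2, rt
Reagents that add atoms: none
Why: MnO2 oxidises only the allylic alcohol and so restores the enone without touching the isolated alkenes or the peroxide; the ring carbinol stereocenter disappears.

Step 16
Reactants: 24 methyl (2S,3S)-3-{[(3R,6E)-3,7-dimethyl-9-(2,6,6-trimethyl-3-oxocyclohex-1-en-1-yl)nona-1,6-dien-3-yl]peroxy}-2-methylpent-4-enoate
Product: 25 methyl (2S)-2-[(3S,6R)-6-methyl-6-[(3E)-4-methyl-6-(2,6,6-trimethyl-3-oxocyclohex-1-en-1-yl)hex-3-en-1-yl]-3,6-dihydro-1,2-dioxin-3-yl]propanoate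
Conditions: (H2IMes)Cl2Ru=CH(C6H4-2-OiPr) (second-generation Hoveyda–Grubbs catalyst, 10 mol%), 1,4-benzoquinone (20 mol%), CH2Cl2 (2 mM), 40 °C, slow argon purge
Reagents that add atoms: none
Why: Proposed new method: ring-closing metathesis across a peroxide tether, in which the ruthenium alkylidene should load on the less hindered vinyl group at C3 (secondary allylic), add to the C6 vinyl group in a ruthenacyclobutane and cyclorevert to the C4=C5 bond and Ru=CH2, ethene being lost. The closest known reaction types are ring-closing metathesis of bis-allylic ethers to 3,6-dihydro-2H-pyrans and of N,O-diallylhydroxylamines to 3,6-dihydro-1,2-oxazines, and cross-metathesis on alkenyl dialkyl peroxides, which shows that ruthenium carbenes can coexist with an O–O bond. The 1,2-dioxine ring is closed as a six-membered ring by alkene metathesis between C4 and C5, and the ring can only hold the cis alkene. No stereocenter is formed: C6, C3 and Cα arrive from steps 7, 11 and 8, and the neutral conditions avoid base-induced Kornblum–DeLaMare cleavage at the allylic C3–H. The step needs chemoselectivity against the five-membered closure of a C5 carbene onto the C3'=C4' trisubstituted alkene (the linalool-type ring closure); this is secured because the carbene forms first at C4, from which only the dioxine closure is within reach, and because a carbene at C5 meets the monosubstituted C4 alkene faster than the trisubstituted one, while the tetrasubstituted enone is inert. The O–O bond is protected by a phosphine-free catalyst (free PCy3 would deoxygenate the peroxide), by benzoquinone, which intercepts ruthenium hydrides, and by high dilution against oligomerisation.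

Step 17
Reactants: 25 methyl (2S)-2-[(3S,6R)-6-methyl-6-[(3E)-4-methyl-6-(2,6,6-trimethyl-3-oxocyclohex-1-en-1-yl)hex-3-en-1-yl]-3,6-dihydro-1,2-dioxin-3-yl]propanoate
Product: 26 methyl (2S)-2-[(3S,6R)-6-methyl-6-[(3E)-4-methyl-6-(2,6,6-trimethyl-3-oxocyclohex-1-en-1-yl)hex-3-en-1-yl]-1,2-dioxan-3-yl]propanoate
Conditions: KO2CN=NCO2K (10 equiv), AcOH (20 equiv), CH2Cl2/MeOH, −20 to 0 °C
Reagents that add atoms: none
Why: Diimide transfers H2 in a concerted syn fashion to the cis-disubstituted ring alkene much faster than to the trisubstituted chain alkene or the tetrasubstituted enone and, unlike catalytic hydrogenation, does not cleave the O–O bond (diimide reduction of a 3,6-dihydro-1,2-dioxine); no stereocenter changes.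

**Compound list**

1 | dihydro-β-ionone, 4-(2,6,6-trimethylcyclohex-1-en-1-yl)butan-2-one | CC(=O)CCC1=C(C)CCCC1(C)C | starting material
2 | diethyl 4-(2,6,6-trimethylcyclohex-1-en-1-yl)but-1-en-2-yl phosphate | C=C(OP(=O)(OCC)OCC)CCC1=C(C)CCCC1(C)C | intermediate
3 | 2-(but-3-yn-1-yl)-1,3,3-trimethylcyclohex-1-ene | C#CCCC1=C(C)CCCC1(C)C | intermediate
4 | dimethyl[(1E)-2-methyl-4-(2,6,6-trimethylcyclohex-1-en-1-yl)but-1-en-1-yl]alumane | C[Al](C)/C=C(\C)CCC1=C(C)CCCC1(C)C | intermediate
5 | 2-[(3E)-4-iodo-3-methylbut-3-en-1-yl]-1,3,3-trimethylcyclohex-1-ene | I/C=C(\C)CCC1=C(C)CCCC1(C)C | intermediate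
6 | 3-[(3E)-4-iodo-3-methylbut-3-en-1-yl]-2,4,4-trimethylcyclohex-2-en-1-one | I/C=C(\C)CCC1=C(C)C(=O)CCC1(C)C | intermediate
7 | (2E)-3-methylpent-2-en-4-yn-1-ol | OC/C=C(\C)C#C | starting material
8 | (2E)-3-methylpenta-2,4-dien-1-ol | OC/C=C(\C)C=C | intermediate
9 | 9-[(3E)-5-(9-borabicyclo[3.3.1]nonan-9-yloxy)-3-methylpent-3-en-1-yl]-9-borabicyclo[3.3.1]nonane | C(CB1C2CCCC1CCC2)/C(C)=C/COB1C2CCCC1CCC2 | intermediate
10 | 3-[(3E,7E)-9-hydroxy-3,7-dimethylnona-3,7-dien-1-yl]-2,4,4-trimethylcyclohex-2-en-1-one | OC/C=C(\C)CC/C=C(\C)CCC1=C(C)C(=O)CCC1(C)C | intermediate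
11 | 3-{(3E)-6-[(2S,3S)-3-(hydroxymethyl)-2-methyloxiran-2-yl]-3-methylhex-3-en-1-yl}-2,4,4-trimethylcyclohex-2-en-1-one | OC[C@@H]1O[C@@]1(C)CC/C=C(\C)CCC2=C(C)C(=O)CCC2(C)C | intermediate
12 | 3-[(3E,7R,8S)-7-hydroperoxy-8,9-dihydroxy-3,7-dimethylnon-3-en-1-yl]-2,4,4-trimethylcyclohex-2-en-1-one | OC[C@H](O)[C@](C)(OO)CC/C=C(\C)CCC1=C(C)C(=O)CCC1(C)C | intermediate
13 | (4S)-4-benzyl-3-propanoyl-1,3-oxazolidin-2-one | CCC(=O)N1[C@@H](Cc2ccccc2)COC1=O | starting material
14 | methyl glyoxylate | COC(=O)C=O | starting material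
15 | (Z)-dibutylboron enolate of 13 | C/C=C(\OB(CCCC)CCCC)N1[C@@H](Cc2ccccc2)COC1=O | intermediate
16 | O-dibutylboryl aldolate of 17 | COC(=O)[C@@H](OB(CCCC)CCCC)[C@H](C)C(=O)N1[C@@H](Cc2ccccc2)COC1=O | intermediate
17 | methyl (2S,3S)-4-[(4S)-4-benzyl-2-oxo-1,3-oxazolidin-3-yl]-2-hydroxy-3-methyl-4-oxobutanoate | COC(=O)[C@@H](O)[C@H](C)C(=O)N1[C@@H](Cc2ccccc2)COC1=O | intermediate
18 | dimethyl (2S,3S)-2-hydroxy-3-methylbutanedioate | COC(=O)[C@@H](O)[C@H](C)C(=O)OC | intermediate
19 | dimethyl (2S,3S)-3-methyl-2-[(trifluoromethanesulfonyl)oxy]butanedioate | COC(=O)[C@@H](OS(=O)(=O)C(F)(F)F)[C@H](C)C(=O)OC | intermediate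
20 | dimethyl (2R,3S)-2-{[(2S,3R,6E)-1,2-dihydroxy-3,7-dimethyl-9-(2,6,6-trimethyl-3-oxocyclohex-1-en-1-yl)non-6-en-3-yl]peroxy}-3-methylbutanedioate | COC(=O)[C@@H](C)[C@@H](OO[C@@](C)([C@@H](O)CO)CC/C=C(\C)CCC1=C(C)C(=O)CCC1(C)C)C(=O)OC | intermediate
21 | methyl (2S,3R)-3-{[(2S,3R,6E)-1,2-dihydroxy-9-(3-hydroxy-2,6,6-trimethylcyclohex-1-en-1-yl)-3,7-dimethylnon-6-en-3-yl]peroxy}-2-methyl-4-oxobutanoate, ring carbinol epimers | COC(=O)[C@@H](C)[C@@H](OO[C@@](C)([C@@H](O)CO)CC/C=C(\C)CCC1=C(C)C(O)CCC1(C)C)C=O | intermediate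
22 | methyl (2S,3R)-3-{[(2R,5E)-8-(3-hydroxy-2,6,6-trimethylcyclohex-1-en-1-yl)-2,6-dimethyl-1-oxooct-5-en-2-yl]peroxy}-2-methyl-4-oxobutanoate, ring carbinol epimers | COC(=O)[C@@H](C)[C@@H](OO[C@@](C)(C=O)CC/C=C(\C)CCC1=C(C)C(O)CCC1(C)C)C=O | intermediate
23 | methyl (2S,3S)-3-{[(3R,6E)-9-(3-hydroxy-2,6,6-trimethylcyclohex-1-en-1-yl)-3,7-dimethylnona-1,6-dien-3-yl]peroxy}-2-methylpent-4-enoate, ring carbinol epimers | COC(=O)[C@@H](C)[C@@H](OO[C@@](C)(C=C)CC/C=C(\C)CCC1=C(C)C(O)CCC1(C)C)C=C | intermediate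
24 | methyl (2S,3S)-3-{[(3R,6E)-3,7-dimethyl-9-(2,6,6-trimethyl-3-oxocyclohex-1-en-1-yl)nona-1,6-dien-3-yl]peroxy}-2-methylpent-4-enoate | COC(=O)[C@@H](C)[C@@H](OO[C@@](C)(C=C)CC/C=C(\C)CCC1=C(C)C(=O)CCC1(C)C)C=C | intermediate
25 | methyl (2S)-2-[(3S,6R)-6-methyl-6-[(3E)-4-methyl-6-(2,6,6-trimethyl-3-oxocyclohex-1-en-1-yl)hex-3-en-1-yl]-3,6-dihydro-1,2-dioxin-3-yl]propanoate | COC(=O)[C@@H](C)[C@@H]1C=C[C@@](C)(CC/C=C(\C)CCC2=C(C)C(=O)CCC2(C)C)OO1 | intermediate
26 | methyl (2S)-2-[(3S,6R)-6-methyl-6-[(3E)-4-methyl-6-(2,6,6-trimethyl-3-oxocyclohex-1-en-1-yl)hex-3-en-1-yl]-1,2-dioxan-3-yl]propanoate | COC(=O)[C@@H](C)[C@@H]1CC[C@@](C)(CC/C=C(\C)CCC2=C(C)C(=O)CCC2(C)C)OO1 | target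

**Summary**

Total step count: 17. Longest linear sequence: 13 steps (1, 2, 3, 5, 6, 7, 11, 12, 13, 14, 15, 16, 17).

Steps most likely to fail:

1. Step 16 (bears the label). What may go wrong: electron transfer from the ruthenium centre to the allylic O–O bond with loss of catalyst and peroxide, ruthenium-hydride isomerisation of the allylic peroxide, or ring closure of a C5 carbene onto the side-chain alkene. The fallback uses known chemistry and closes the dioxane at the O2–C3 bond instead; it sets out from 12 and comes back at 26. The hydroperoxide of 12 is capped with 2-methoxypropene (pyridinium p-toluenesulfonate, CH2Cl2, −20 °C) to give the peroxyketal diol F1. NaIO4 cleaves the diol to the aldehyde F2, and (triphenylphosphoranylidene)acetaldehyde gives the (E)-enal F3. Organocatalytic transfer hydrogenation (Hantzsch ester, dibenzylammonium trifluoroacetate) saturates it to the aldehyde F4, and methyl 2-(triphenylphosphoranylidene)propanoate gives the (E)-enoate F5. Aqueous acetic acid frees the hydroperoxide F6, and HNEt2 in CF3CH2OH then closes the ring by intramolecular 6-exo-trig peroxy-Michael addition to give 26 together with its C3 and Cα epimers, which would have to be separated. C6 keeps its configuration; the control at C3 and Cα is given up.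

2. Step 11. What may go wrong: E2 loss of triflate toward the methylfumarate or methylmaleate diester, and base-induced Kornblum–DeLaMare fragmentation of the α-peroxy ester once it has formed. The fallback reverses the order of the two C–O bond formations; it sets out from 19 and 11 and comes back at 20. Triflate 19 is displaced by H2O2 itself (anhydrous H2O2 in Et2O, 2,6-lutidine, −40 °C; a small, weakly basic nucleophile, inversion) to give the secondary hydroperoxide dimethyl (2R,3S)-2-hydroperoxy-3-methylbutanedioate F7. F7 is then used in place of H2O2 to open epoxy alcohol 11 at the tertiary carbon (H3PMo12O40, Et2O), which gives 20 without strong base and without passing through 12.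

3. Step 14. What may go wrong: enolisation of the α-peroxy aldehyde by the basic ylide, leading to epimerisation at C3 or to cleavage of the peroxide. The fallback is a Peterson olefination; it sets out from 22 and comes back at 23. The less basic organocerium reagent made from Me3SiCH2MgCl and CeCl3 adds to both aldehydes at −78 °C to give the bis(β-hydroxysilane) F8 (carbinol epimers), and acid-mediated anti-elimination (catalytic H2SO4, THF, 0 °C) gives 23.

Further compounds
F1 | step 16 | 3-[(3E,7R,8S)-8,9-dihydroxy-7-[(2-methoxypropan-2-yl)peroxy]-3,7-dimethylnon-3-en-1-yl]-2,4,4-trimethylcyclohex-2-en-1-one | OC[C@H](O)[C@](C)(OOC(C)(C)OC)CC/C=C(\C)CCC1=C(C)C(=O)CCC1(C)C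
F2 | step 16 | (2R,5E)-2-[(2-methoxypropan-2-yl)peroxy]-2,6-dimethyl-8-(2,6,6-trimethyl-3-oxocyclohex-1-en-1-yl)oct-5-enal | O=C[C@](C)(OOC(C)(C)OC)CC/C=C(\C)CCC1=C(C)C(=O)CCC1(C)C
F3 | step 16 | (2E,4R,7E)-4-[(2-methoxypropan-2-yl)peroxy]-4,8-dimethyl-10-(2,6,6-trimethyl-3-oxocyclohex-1-en-1-yl)deca-2,7-dienal | O=C/C=C/[C@](C)(OOC(C)(C)OC)CC/C=C(\C)CCC1=C(C)C(=O)CCC1(C)C
F4 | step 16 | (4R,7E)-4-[(2-methoxypropan-2-yl)peroxy]-4,8-dimethyl-10-(2,6,6-trimethyl-3-oxocyclohex-1-en-1-yl)dec-7-enal | O=CCC[C@](C)(OOC(C)(C)OC)CC/C=C(\C)CCC1=C(C)C(=O)CCC1(C)C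
F5 | step 16 | methyl (2E,6R,9E)-6-[(2-methoxypropan-2-yl)peroxy]-2,6,10-trimethyl-12-(2,6,6-trimethyl-3-oxocyclohex-1-en-1-yl)dodeca-2,9-dienoate | COC(=O)/C(C)=C/CC[C@](C)(OOC(C)(C)OC)CC/C=C(\C)CCC1=C(C)C(=O)CCC1(C)C
F6 | step 16 | methyl (2E,6R,9E)-6-hydroperoxy-2,6,10-trimethyl-12-(2,6,6-trimethyl-3-oxocyclohex-1-en-1-yl)dodeca-2,9-dienoate | COC(=O)/C(C)=C/CC[C@](C)(OO)CC/C=C(\C)CCC1=C(C)C(=O)CCC1(C)C
F7 | step 11 | dimethyl (2R,3S)-2-hydroperoxy-3-methylbutanedioate | COC(=O)[C@@H](C)[C@@H](OO)C(=O)OC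
F8 | step 14 | methyl (2S,3R)-4-hydroxy-3-{[(3R,6E)-2-hydroxy-9-(3-hydroxy-2,6,6-trimethylcyclohex-1-en-1-yl)-3,7-dimethyl-1-(trimethylsilyl)non-6-en-3-yl]peroxy}-2-methyl-5-(trimethylsilyl)pentanoate, carbinol epimers | COC(=O)[C@@H](C)[C@@H](OO[C@@](C)(C(O)C[Si](C)(C)C)CC/C=C(\C)CCC1=C(C)C(O)CCC1(C)C)C(O)C[Si](C)(C)C
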